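**Retrosynthetic overview**
- Last step: an intramolecular Ni/Cr (Nozaki–Hiyama–Kishi) coupling of a C8 enol triflate with a C7 (Z)-enal forms the C7–C8 bond, closing the ten-membered ring, and the resulting alkoxide lactonises to the butenolide.
- Before that: the C2–C3 bond is made by catalyst-controlled addition of a C3–C7 homoallylic zinc reagent to the C2 aldehyde; the tiglate follows.
- Ring A (C1, C10, C14) comes first, from an asymmetric Diels–Alder reaction of a (2E)-2-methyl enal (which already carries C8, C17, C18 as an enol triflate ester) with a 1-silyloxypentadiene; a singlet-oxygen ene/dehydration then gives the 14-acetoxy enone.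
- Ring order: ring A, then the ten-membered ring and the butenolide together.

Assumption: briarane numbering is used (C1 quaternary carbon with CH3-15; C2 tiglate carbinol; C5(CH3-16)=C6; C7 lactone O–CH; C8=C17(CH3-19); C18 lactone C=O; C9H2; C10H; C11(CH3-20)=C12; C13 ketone; C14 acetate carbinol), the target is (1R,2S,5Z,7R,10R,14S), and (2Z)-3-methylpent-2-en-4-yn-1-ol is taken as a commercial building block.

**Step 1**
Reactants: 1 4-methylpent-3-enoic acid; 2 methyl propanoate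
Product: 5 methyl 2,6-dimethyl-3-oxohept-5-enoate, via acyl imidazole 3 (not isolated), via lithium enolate 4 (not isolated)
Conditions: 1, 1,1'-carbonyldiimidazole, THF, rt; separately 2 (2.2 equiv), LiN(iPr)2, THF, −78 °C; add 3 to 4, −78 °C; aq. NH4Cl
Reagents that add atoms: none
Why: Crossed Claisen acylation of an ester enolate by an acyl imidazole, the second equivalent of enolate deprotonating the β-keto ester so that it is not acylated again; the only stereocentre (C17) is enolisable and is removed in step 2.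

**Step 2**
Reactants: 5 methyl 2,6-dimethyl-3-oxohept-5-enoate
Product: 6 methyl (2Z)-2,6-dimethyl-3-{[(trifluoromethyl)sulfonyl]oxy}hepta-2,5-dienoate
Conditions: Tf2O, sat. aq. LiOH, toluene, 5 °C
Reagents that add atoms: trifluoromethanesulfonic anhydride, O=S(=O)(OS(=O)(=O)C(F)(F)F)C(F)(F)F
Why: Schotten–Baumann enol triflation of the lithium-chelated (Z)-enolate of a β-keto ester puts the triflate cis to the ester, the geometry that later lets O7 reach C18.

**Step 3**
Reactants: 6 methyl (2Z)-2,6-dimethyl-3-(triflyloxy)hepta-2,5-dienoate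
Product: 7 methyl (2Z,5E)-2,6-dimethyl-7-oxo-3-(triflyloxy)hepta-2,5-dienoate
Conditions: SeO2 (1.2 equiv), 1,4-dioxane, 80 °C
Reagents that add atoms: selenium dioxide, O=[Se]=O
Why: Riley allylic oxidation (ene reaction then [2,3] shift) converts the (E)-methyl of the prenyl terminus into the (E)-enal, while the electron-poor enol triflate alkene does not react.

**Step 4**
Reactants: 8 (2E)-pent-2-enal
Product: 9 triisopropyl{[(1E,3E)-penta-1,3-dien-1-yl]oxy}silane
Conditions: iPr3SiOTf, Et3N, Et2O, 0 °C → rt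
Reagents that add atoms: triisopropylsilyl trifluoromethanesulfonate, CC(C)[Si](C(C)C)(C(C)C)OS(=O)(=O)C(F)(F)F
Why: Silyl dienol ether formation by γ-deprotonation of the O-silylated enal gives mainly the (1E,3E)-diene, and minor geometric isomers cannot adopt the s-cis form and stay unreacted in step 5.

**Step 5**
Reactants: 7 methyl (2Z,5E)-2,6-dimethyl-7-oxo-3-(triflyloxy)hepta-2,5-dienoate; 9 triisopropyl{[(1E,3E)-penta-1,3-dien-1-yl]oxy}silane
Product: 11 methyl (2Z)-4-[(1R,2S,5R,6S)-6-formyl-5-hydroxy-2,6-dimethylcyclohex-3-en-1-yl]-2-methyl-3-(triflyloxy)but-2-enoate, via silyl ether 10 (not isolated)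
Conditions: (S)-B-(2-methylphenyl) diphenylprolinol oxazaborolidine·HNTf2 (20 mol %), 9 (3 equiv), CH2Cl2, −78 → −20 °C; then HF·pyridine, THF, 0 °C → rt
Reagents that add atoms: none
Why: Proposed new method: enantioselective Diels–Alder reaction of a β-alkyl α-methyl (E)-enal bearing an enol triflate with a 1-silyloxy-4-methyl diene under a protonated (S)-oxazaborolidine as chiral boron Lewis acid; boron binds the formyl oxygen (supported by the formyl C–H···O contact) and holds the s-trans enal over the aryl group, so 9 adds to the open face with the formyl group endo; the silyloxy group makes C11 the nucleophilic diene terminus, so the C10–C11 bond leads and C14–C1 closes the ring (ortho adduct); the (E)-enal puts C2 and C9 trans, endo addition puts O14 cis to C2, and the catalyst face (the sense assigned by analogy with 2-substituted acroleins) sets C1, C10 and C14 as in the target, C11 being removed in step 6; the closest known reaction type is the oxazaborolidinium-catalysed Diels–Alder reaction of 2-substituted acroleins with simple dienes, not yet shown for a β-substituted α-methyl enal with a 1,4-disubstituted oxygenated diene forming four contiguous stereocentres; fluoride then cleaves the allylic silyl ether.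

**Step 6**
Reactants: 11 methyl (2Z)-4-[(1R,2S,5R,6S)-6-formyl-5-hydroxy-2,6-dimethylcyclohex-3-en-1-yl]-2-methyl-3-(triflyloxy)but-2-enoate
Product: 14 methyl (2Z)-4-[(1R,5S,6S)-5-acetoxy-6-formyl-2,6-dimethyl-4-oxocyclohex-2-en-1-yl]-2-methyl-3-(triflyloxy)but-2-enoate, via hydroperoxide 12 (not isolated), via peracetate 13 (not isolated)
Conditions: O2, tetraphenylporphyrin (cat.), visible light, CH2Cl2, 0 °C; then Ac2O, pyridine, DMAP (cat.), 0 °C → rt
Reagents that add atoms: oxygen, O=O; acetic anhydride, CC(=O)OC(C)=O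
Why: Schenck ene reaction then Kornblum–DeLaMare dehydration: singlet oxygen bonds to C13 on the face of the two allylic hydrogens and removes the pseudoaxial H-11 (H-14 is geminal to oxygen and pseudoequatorial in the favoured half-chair), moving the alkene to C11=C12; Ac2O acetylates O14 and the hydroperoxide and pyridine eliminates acetate to give the enone, with C14 (S) unchanged under these mild conditions.

**Step 7**
Reactants: 15 (2Z)-3-methylpent-2-en-4-yn-1-ol
Product: 16 triethyl{[(2Z)-3-methylpent-2-en-4-yn-1-yl]oxy}silane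
Conditions: Et3SiCl, imidazole, CH2Cl2, 0 °C
Reagents that add atoms: chlorotriethylsilane, CC[Si](Cl)(CC)CC
Why: Standard silylation of a primary alcohol, the triethylsilyl group being chosen because step 12 oxidises it directly to the aldehyde.

**Step 8**
Reactants: 16 triethyl{[(2Z)-3-methylpent-2-en-4-yn-1-yl]oxy}silane
Product: 17 triethyl{[(2Z)-3-methylpenta-2,4-dien-1-yl]oxy}silane
Conditions: H2 (1 atm), Pd/CaCO3 poisoned with Pb(OAc)2, quinoline, hexane, rt
Reagents that add atoms: none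
Why: Lindlar semi-hydrogenation stops at the terminal vinyl group and leaves the (Z)-trisubstituted alkene untouched.

**Step 9**
Reactants: 17 triethyl{[(2Z)-3-methylpenta-2,4-dien-1-yl]oxy}silane
Product: 19 triethyl{[(2Z)-5-iodo-3-methylpent-2-en-1-yl]oxy}silane, via alkylborane 18 (not isolated)
Conditions: 9-BBN, THF, 0 °C → rt; then NaOMe, I2, MeOH, 0 °C
Reagents that add atoms: iodine, II
Why: Anti-Markovnikov hydroboration of the monosubstituted alkene of the diene (9-BBN is far slower on the trisubstituted alkene), then base-induced iodinolysis of the primary B–C bond.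

**Step 10**
Reactants: 14 methyl (2Z)-4-[(1R,5S,6S)-5-acetoxy-6-formyl-2,6-dimethyl-4-oxocyclohex-2-en-1-yl]-2-methyl-3-(triflyloxy)but-2-enoate; 19 triethyl{[(2Z)-5-iodo-3-methylpent-2-en-1-yl]oxy}silane
Product: 21 methyl (2Z)-4-{(1R,5S,6R)-5-acetoxy-6-[(1S,4Z)-1-hydroxy-4-methyl-6-(triethylsilyloxy)hex-4-en-1-yl]-2,6-dimethyl-4-oxocyclohex-2-en-1-yl}-2-methyl-3-(triflyloxy)but-2-enoate, via dialkylzinc 20 (not isolated)
Conditions: 19 (3 equiv), Et2Zn, CuI (cat.), 55 °C, then evaporate; 14, Ti(OiPr)4, (1R,2R)-1,2-bis(trifluoromethanesulfonamido)cyclohexane (10 mol %), toluene, −20 °C; cold aq. NH4Cl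
Reagents that add atoms: none
Why: Iodine–zinc exchange followed by titanium bis-sulfonamide-catalysed addition of the functionalised dialkylzinc, which reacts only with the aldehyde (ketone, esters and triflate are inert); the (1R,2R)-ligand directs the alkyl group to the Si face and gives (2S), overriding the Felkin bias of the α-quaternary aldehyde.

**Step 11**
Reactants: 21 (the 2S carbinol of step 10); 22 (2E)-2-methylbut-2-enoyl chloride
Product: 23 methyl (2Z)-4-{(1R,5S,6R)-5-acetoxy-2,6-dimethyl-6-[(1S,4Z)-4-methyl-1-{[(2E)-2-methylbut-2-enoyl]oxy}-6-(triethylsilyloxy)hex-4-en-1-yl]-4-oxocyclohex-2-en-1-yl}-2-methyl-3-(triflyloxy)but-2-enoate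
Conditions: DMAP, Et3N, CH2Cl2, 0 → 40 °C
Reagents that add atoms: none
Why: DMAP-catalysed acylation of the hindered secondary alcohol through the acylpyridinium ion, under conditions that should not cause 1,3-acetyl migration from O14, with C2 retained.

**Step 12**
Reactants: 23 (the tiglate of step 11)
Product: 24 methyl (2Z)-4-{(1R,5S,6R)-5-acetoxy-2,6-dimethyl-6-[(1S,4Z)-4-methyl-1-{[(2E)-2-methylbut-2-enoyl]oxy}-6-oxohex-4-en-1-yl]-4-oxocyclohex-2-en-1-yl}-2-methyl-3-(triflyloxy)but-2-enoate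
Conditions: (COCl)2, DMSO, CH2Cl2, −78 → −30 °C; then Et3N, −78 → 0 °C
Reagents that add atoms: none
Why: Swern oxidation applied to a primary triethylsilyl ether: the chlorosulfonium ion removes the silyl group and the alkoxysulfonium ylide collapses to the aldehyde at low temperature, so the (Z)-enal is not isomerised.

**Step 13**
Reactants: 24 (the enal of step 12)
Product: 26 (1R,2S,5Z,7R,10R,14S)-14-acetoxy-13-oxo-2-{[(2E)-2-methylbut-2-enoyl]oxy}briara-5,8(17),11-trien-18,7-olide, via hydroxy ester 25 (not isolated)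
Conditions: CrCl2 (12 equiv), NiCl2 (0.2 equiv), DMSO, 2 mM, slow addition, rt; aq. NH4Cl; then pyridinium p-toluenesulfonate (cat.), CH2Cl2
Reagents that add atoms: none
Why: Intramolecular Nozaki–Hiyama–Kishi coupling: zerovalent nickel (from NiCl2 and CrCl2) inserts into the enol triflate, the vinylchromium species adds only to the aldehyde to close the ten-membered ring at C7–C8, and the C7 alkoxide, held cis to the ester, lactonises to the butenolide; (7R) is expected from the transition state that keeps O7 on the ring periphery and H-7 inside, but this is substrate control that has to be verified.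

**Compound list**
1 | 4-methylpent-3-enoic acid | CC(C)=CCC(=O)O | starting material
2 | methyl propanoate | CCC(=O)OC | starting material
3 | 1-(4-methylpent-3-enoyl)-1H-imidazole | CC(C)=CCC(=O)n1ccnc1 | intermediate
4 | lithium 1-methoxyprop-1-en-1-olate | [Li+].CC=C([O-])OC | intermediate
5 | methyl 2,6-dimethyl-3-oxohept-5-enoate (racemic, enolisable) | CC(C)=CCC(=O)C(C)C(=O)OC | intermediate
6 | methyl (2Z)-2,6-dimethyl-3-{[(trifluoromethyl)sulfonyl]oxy}hepta-2,5-dienoate | CC(C)=CC/C(OS(=O)(=O)C(F)(F)F)=C(\C)C(=O)OC | intermediate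
7 | methyl (2Z,5E)-2,6-dimethyl-7-oxo-3-(triflyloxy)hepta-2,5-dienoate | O=C/C(C)=C/C/C(OS(=O)(=O)C(F)(F)F)=C(\C)C(=O)OC | intermediate
8 | (2E)-pent-2-enal | CC/C=C/C=O | starting material
9 | triisopropyl{[(1E,3E)-penta-1,3-dien-1-yl]oxy}silane | CC(C)[Si](C(C)C)(C(C)C)O/C=C/C=C/C | intermediate
10 | methyl (2Z)-4-{(1R,2S,5R,6S)-6-formyl-2,6-dimethyl-5-[(triisopropylsilyl)oxy]cyclohex-3-en-1-yl}-2-methyl-3-(triflyloxy)but-2-enoate | O=C[C@]1(C)[C@H](O[Si](C(C)C)(C(C)C)C(C)C)C=C[C@H](C)[C@H]1C/C(OS(=O)(=O)C(F)(F)F)=C(\C)C(=O)OC | intermediate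
11 | methyl (2Z)-4-[(1R,2S,5R,6S)-6-formyl-5-hydroxy-2,6-dimethylcyclohex-3-en-1-yl]-2-methyl-3-(triflyloxy)but-2-enoate | O=C[C@]1(C)[C@H](O)C=C[C@H](C)[C@H]1C/C(OS(=O)(=O)C(F)(F)F)=C(\C)C(=O)OC | intermediate
12 | methyl (2Z)-4-[(1R,4S,5S,6S)-6-formyl-4-hydroperoxy-5-hydroxy-2,6-dimethylcyclohex-2-en-1-yl]-2-methyl-3-(triflyloxy)but-2-enoate | O=C[C@]1(C)[C@H](O)[C@@H](OO)C=C(C)[C@H]1C/C(OS(=O)(=O)C(F)(F)F)=C(\C)C(=O)OC | intermediate
13 | methyl (2Z)-4-[(1R,4S,5S,6S)-5-acetoxy-4-(acetylperoxy)-6-formyl-2,6-dimethylcyclohex-2-en-1-yl]-2-methyl-3-(triflyloxy)but-2-enoate | O=C[C@]1(C)[C@H](OC(C)=O)[C@@H](OOC(C)=O)C=C(C)[C@H]1C/C(OS(=O)(=O)C(F)(F)F)=C(\C)C(=O)OC | intermediate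
14 | methyl (2Z)-4-[(1R,5S,6S)-5-acetoxy-6-formyl-2,6-dimethyl-4-oxocyclohex-2-en-1-yl]-2-methyl-3-(triflyloxy)but-2-enoate | O=C[C@]1(C)[C@H](OC(C)=O)C(=O)C=C(C)[C@H]1C/C(OS(=O)(=O)C(F)(F)F)=C(\C)C(=O)OC | intermediate
15 | (2Z)-3-methylpent-2-en-4-yn-1-ol | OC/C=C(/C)C#C | starting material
16 | triethyl{[(2Z)-3-methylpent-2-en-4-yn-1-yl]oxy}silane | CC[Si](CC)(CC)OC/C=C(/C)C#C | intermediate
17 | triethyl{[(2Z)-3-methylpenta-2,4-dien-1-yl]oxy}silane | CC[Si](CC)(CC)OC/C=C(/C)C=C | intermediate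
18 | 9-[(3Z)-3-methyl-5-(triethylsilyloxy)pent-3-en-1-yl]-9-borabicyclo[3.3.1]nonane | CC[Si](CC)(CC)OC/C=C(/C)CCB1C2CCCC1CCC2 | intermediate
19 | triethyl{[(2Z)-5-iodo-3-methylpent-2-en-1-yl]oxy}silane | CC[Si](CC)(CC)OC/C=C(/C)CCI | intermediate
20 | bis[(3Z)-3-methyl-5-(triethylsilyloxy)pent-3-en-1-yl]zinc | CC[Si](CC)(CC)OC/C=C(/C)CC[Zn]CC/C(C)=C\CO[Si](CC)(CC)CC | intermediate
21 | methyl (2Z)-4-{(1R,5S,6R)-5-acetoxy-6-[(1S,4Z)-1-hydroxy-4-methyl-6-(triethylsilyloxy)hex-4-en-1-yl]-2,6-dimethyl-4-oxocyclohex-2-en-1-yl}-2-methyl-3-(triflyloxy)but-2-enoate | O[C@@H](CC/C(C)=C\CO[Si](CC)(CC)CC)[C@]1(C)[C@H](OC(C)=O)C(=O)C=C(C)[C@H]1C/C(OS(=O)(=O)C(F)(F)F)=C(\C)C(=O)OC | intermediate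
22 | (2E)-2-methylbut-2-enoyl chloride (tigloyl chloride) | C/C=C(\C)C(Cl)=O | starting material
23 | methyl (2Z)-4-{(1R,5S,6R)-5-acetoxy-2,6-dimethyl-6-[(1S,4Z)-4-methyl-1-{[(2E)-2-methylbut-2-enoyl]oxy}-6-(triethylsilyloxy)hex-4-en-1-yl]-4-oxocyclohex-2-en-1-yl}-2-methyl-3-(triflyloxy)but-2-enoate | C/C=C(\C)C(=O)O[C@@H](CC/C(C)=C\CO[Si](CC)(CC)CC)[C@]1(C)[C@H](OC(C)=O)C(=O)C=C(C)[C@H]1C/C(OS(=O)(=O)C(F)(F)F)=C(\C)C(=O)OC | intermediate
24 | methyl (2Z)-4-{(1R,5S,6R)-5-acetoxy-2,6-dimethyl-6-[(1S,4Z)-4-methyl-1-{[(2E)-2-methylbut-2-enoyl]oxy}-6-oxohex-4-en-1-yl]-4-oxocyclohex-2-en-1-yl}-2-methyl-3-(triflyloxy)but-2-enoate | C/C=C(\C)C(=O)O[C@@H](CC/C(C)=C\C=O)[C@]1(C)[C@H](OC(C)=O)C(=O)C=C(C)[C@H]1C/C(OS(=O)(=O)C(F)(F)F)=C(\C)C(=O)OC | intermediate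
25 | methyl (1R,2S,5Z,7R,8(17)Z,10R,14S)-14-acetoxy-7-hydroxy-13-oxo-2-{[(2E)-2-methylbut-2-enoyl]oxy}briara-5,8(17),11-trien-18-oate (ten-membered-ring hydroxy ester) | C/C=C(\C)C(=O)O[C@H]1CC/C(C)=C\[C@@H](O)/C(=C(/C)C(=O)OC)C[C@@H]2C(C)=CC(=O)[C@@H](OC(C)=O)[C@@]12C | intermediate
26 | (1R,2S,5Z,7R,10R,14S)-14-acetoxy-13-oxo-2-{[(2E)-2-methylbut-2-enoyl]oxy}briara-5,8(17),11-trien-18,7-olide (CNP0218548.3) | C/C=C(\C)C(=O)O[C@H]1CC/C(C)=C\[C@H]2OC(=O)C(C)=C2C[C@@H]2C(C)=CC(=O)[C@@H](OC(C)=O)[C@@]12C | target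

**Step count**
Total: 13 steps. Longest linear sequence: 9 steps (1, 2, 3, 5, 6, 10, 11, 12, 13).

**Three steps most likely to fail**

Step 5 (the proposed new cycloaddition). The partners are hindered, and reactivity, endo selectivity and the facial sense are all untested for this substrate pair. Fallback with known chemistry, setting out from 7 and 9 and coming back at 14: the cycloaddition is run with Me2AlCl in CH2Cl2 at −78 °C (achiral Lewis acid Diels–Alder of a silyloxydiene with an α-methyl enal), which gives 10 together with its mirror image, the enantiomeric silyl ether F1. HF·pyridine then gives 11 and the enantiomeric alcohol F2. A lipase kinetic resolution (Burkholderia cepacia lipase, vinyl acetate, tert-butyl methyl ether) acetylates the (R)-carbinol 11 (Kazlauskas rule, quaternary carbon as the large group) to the allylic acetate F3 and leaves F2, which is removed by chromatography. Photooxygenation of F3 as in step 6 gives the acetoxy hydroperoxide F4, and Ac2O/pyridine takes it through 13 to 14.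

Step 10 (C2 configuration against the substrate bias; a 1,3-acetyl shift in the metal alkoxide is a second hazard). Fallback, setting out from 14 and 19 and coming back at 21: if catalyst control is poor, 20 is added with Ti(OiPr)4 alone and 21 is obtained mixed with its C2 epimer, the (2R)-carbinol F5. The mixture is oxidised with Dess–Martin periodinane to the C2 ketone F6. LiAlH(OtBu)3 (THF, −78 °C) then reduces the hindered saturated ketone in preference to the conjugated C13 ketone (the selectivity known from 17-keto steroid enones), and hydride delivered on the Felkin face anti to C10 returns 21; the C2 centre is then set by substrate-controlled reduction instead of catalyst-controlled C–C bond formation.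

Step 13 (ten-membered ring closure at a tetrasubstituted vinyl triflate, and the C7 configuration under substrate control). Fallback, setting out from 14 and coming back at 26: 4-iodo-2-methylbut-1-ene is converted (Et2Zn, CuI) into bis(3-methylbut-3-en-1-yl)zinc F7, which is added to 14 under the conditions of step 10 to give the (2S)-homomethallyl carbinol F8. Tigloyl chloride/DMAP gives the tiglate F9. An intermolecular catalytic asymmetric Ni/Cr coupling of the enol triflate with acrolein (CrCl2 10 mol %, chiral oxazoline–sulfonamide ligand, NiCl2·(2,9-dimethyl-1,10-phenanthroline), Mn, Cp2ZrCl2, LiCl, MeCN) sets C7 under reagent control and gives the acyclic hydroxy ester F10, which lactonises to the γ-vinyl butenolide F11. Ring-closing metathesis (second-generation Hoveyda–Grubbs catalyst, RuCl2(H2IMes)(=CH-C6H4-2-OiPr), toluene, 80 °C, 1 mM, 1,4-benzoquinone) then closes C5=C6, the ten-membered ring enforcing the Z geometry, to give 26.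

**Further compounds**
F1 | step 5 | methyl (2Z)-4-{(1S,2R,5S,6R)-6-formyl-2,6-dimethyl-5-[(triisopropylsilyl)oxy]cyclohex-3-en-1-yl}-2-methyl-3-(triflyloxy)but-2-enoate (enantiomer of 10) | O=C[C@@]1(C)[C@@H](O[Si](C(C)C)(C(C)C)C(C)C)C=C[C@@H](C)[C@@H]1C/C(OS(=O)(=O)C(F)(F)F)=C(\C)C(=O)OC
F2 | step 5 | methyl (2Z)-4-[(1S,2R,5S,6R)-6-formyl-5-hydroxy-2,6-dimethylcyclohex-3-en-1-yl]-2-methyl-3-(triflyloxy)but-2-enoate (enantiomer of 11) | O=C[C@@]1(C)[C@@H](O)C=C[C@@H](C)[C@@H]1C/C(OS(=O)(=O)C(F)(F)F)=C(\C)C(=O)OC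
F3 | step 5 | methyl (2Z)-4-[(1R,2S,5R,6S)-5-acetoxy-6-formyl-2,6-dimethylcyclohex-3-en-1-yl]-2-methyl-3-(triflyloxy)but-2-enoate | O=C[C@]1(C)[C@H](OC(C)=O)C=C[C@H](C)[C@H]1C/C(OS(=O)(=O)C(F)(F)F)=C(\C)C(=O)OC
F4 | step 5 | methyl (2Z)-4-[(1R,4S,5S,6S)-5-acetoxy-6-formyl-4-hydroperoxy-2,6-dimethylcyclohex-2-en-1-yl]-2-methyl-3-(triflyloxy)but-2-enoate | O=C[C@]1(C)[C@H](OC(C)=O)[C@@H](OO)C=C(C)[C@H]1C/C(OS(=O)(=O)C(F)(F)F)=C(\C)C(=O)OC
F5 | step 10 | methyl (2Z)-4-{(1R,5S,6R)-5-acetoxy-6-[(1R,4Z)-1-hydroxy-4-methyl-6-(triethylsilyloxy)hex-4-en-1-yl]-2,6-dimethyl-4-oxocyclohex-2-en-1-yl}-2-methyl-3-(triflyloxy)but-2-enoate (C2 epimer of 21) | O[C@H](CC/C(C)=C\CO[Si](CC)(CC)CC)[C@]1(C)[C@H](OC(C)=O)C(=O)C=C(C)[C@H]1C/C(OS(=O)(=O)C(F)(F)F)=C(\C)C(=O)OC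
F6 | step 10 | methyl (2Z)-4-{(1R,5S,6S)-5-acetoxy-2,6-dimethyl-6-[(4Z)-4-methyl-6-(triethylsilyloxy)hex-4-enoyl]-4-oxocyclohex-2-en-1-yl}-2-methyl-3-(triflyloxy)but-2-enoate | O=C(CC/C(C)=C\CO[Si](CC)(CC)CC)[C@]1(C)[C@H](OC(C)=O)C(=O)C=C(C)[C@H]1C/C(OS(=O)(=O)C(F)(F)F)=C(\C)C(=O)OC
F7 | step 13 | bis(3-methylbut-3-en-1-yl)zinc | C=C(C)CC[Zn]CCC(C)=C
F8 | step 13 | methyl (2Z)-4-{(1R,5S,6R)-5-acetoxy-6-[(1S)-1-hydroxy-4-methylpent-4-en-1-yl]-2,6-dimethyl-4-oxocyclohex-2-en-1-yl}-2-methyl-3-(triflyloxy)but-2-enoate | O[C@@H](CCC(C)=C)[C@]1(C)[C@H](OC(C)=O)C(=O)C=C(C)[C@H]1C/C(OS(=O)(=O)C(F)(F)F)=C(\C)C(=O)OC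
F9 | step 13 | methyl (2Z)-4-{(1R,5S,6R)-5-acetoxy-2,6-dimethyl-6-[(1S)-4-methyl-1-{[(2E)-2-methylbut-2-enoyl]oxy}pent-4-en-1-yl]-4-oxocyclohex-2-en-1-yl}-2-methyl-3-(triflyloxy)but-2-enoate | C/C=C(\C)C(=O)O[C@@H](CCC(C)=C)[C@]1(C)[C@H](OC(C)=O)C(=O)C=C(C)[C@H]1C/C(OS(=O)(=O)C(F)(F)F)=C(\C)C(=O)OC
F10 | step 13 | methyl (2Z,4R)-3-({(1R,5S,6R)-5-acetoxy-2,6-dimethyl-6-[(1S)-4-methyl-1-{[(2E)-2-methylbut-2-enoyl]oxy}pent-4-en-1-yl]-4-oxocyclohex-2-en-1-yl}methyl)-4-hydroxy-2-methylhexa-2,5-dienoate | C/C=C(\C)C(=O)O[C@@H](CCC(C)=C)[C@]1(C)[C@H](OC(C)=O)C(=O)C=C(C)[C@H]1C/C(=C(\C)C(=O)OC)[C@H](O)C=C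
F11 | step 13 | (1S)-1-[(1R,2R,6S)-6-acetoxy-2-{[(2R)-2-ethenyl-4-methyl-5-oxo-2,5-dihydrofuran-3-yl]methyl}-1,3-dimethyl-5-oxocyclohex-3-en-1-yl]-4-methylpent-4-en-1-yl (2E)-2-methylbut-2-enoate | C/C=C(\C)C(=O)O[C@@H](CCC(C)=C)[C@]1(C)[C@H](OC(C)=O)C(=O)C=C(C)[C@H]1CC1=C(C)C(=O)O[C@@H]1C=C
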